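Readings and results were generated by integration for an exercise.

Turning a percent into a molarity is the easy step, and it tests the hunch that more solid substrate lifts the percent of product.

| setting | east | south-east | north-west | winter | dawn |
|---|---|---|---|---|---|
| solid substrate | 1 M | 1 M | 1.1 M | 1.0 M | 2.0 M |
| reagent | 1 M | 1 M | 1 M | 1.00 M | 1.00 M |
| catalyst | 42 mM | 84 mM | 50 mM | 50 mM | 100 mM |
| remark | run made earlier | run made earlier | run made earlier |  |  |
| time |  |  |  | 2.5 d | 0.60 d |

| run | time / d | product / % | solid substrate / % |
|---|---|---|---|
| east | 0.208 | 0.6 | 95.8 |
| east | 0.417 | 2.7 | 93.3 |
| east | 0.625 | 4.1 | 89.6 |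
| east | 1.25 | 11.2 | 81.3 |
| east | 2.50 | 25.3 | 64.6 |
| south-east | 0.208 | 0.8 | 96.0 |
| south-east | 0.625 | 5.7 | 89.4 |
| south-east | 1.25 | 14.7 | 79.8 |
| south-east | 1.67 | 21.6 | 72.5 |
| south-east | 2.50 | 33.3 | 60.2 |
| north-west | 0.208 | 0.1 | 96.9 |
| north-west | 0.625 | 3.3 | 89.5 |
| north-west | 1.25 | 10.4 | 82.1 |
| north-west | 1.67 | 15.0 | 77.4 |
| north-west | 2.50 | 24.6 | 66.8 |

(readings scatter by 0.5 percentage points)

- solid substrate is a solid; its amount is given per volume of the solution
- the numbers in the tables scatter by 0.5 percentage points (one standard deviation)
- at the start none of the solid substrate is in solution
- what has only dissolved of solid substrate counts as not reacted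

- which one finishes higher in amount of product, in percent of the solid substrate charged ("neither" within 2 percentage points) (winter / dawn / neither)
- amount of product at the end, in percent of the solid substrate charged, winter
- amount of product at the end, in percent of the solid substrate charged, dawn

Solid substrate disappears at 0.142 M/d in east and 0.146 M/d in north-west, nearly the same, although north-west holds 1.1 M of solid and 50 mM of catalyst against 1 M and 42 mM in east. That reads as a loss of zero order in the solid, with dissolution as the feed. So product is counted here as the molar yield m, the percent of product times the molarity of solid charged. At fixed reagent, catalyst and time, and while solid stands, m should not move with the solid charged, and the percent goes as m over the charge. At fixed m, going from 1 M to 2.0 M takes 0.301 off the common logarithm of the percent.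

Winter has the catalyst and time of north-west, whose last reading gives 0.271 M, so winter should reach 27.1%. For dawn the reading to use is south-east at 0.625 d, where m = 0.0570 M, the molar yield. Dawn has 100 mM of catalyst and 0.60 d against the 84 mM and 0.625 d of south-east, and taking these two differences to cancel gives 2.85% for dawn. Winter should therefore finish higher than dawn.

The forecast says winter, with 27% and 3%, holding that “Extra solid adds nothing”.

The flask gives winter, with 27.2% for winter and 3.12% for dawn; the dawn figure is 0.0624 M of product against the m = 0.0570 M read in south-east.

    starting material + reagent + catalyst → catalyst + product (k = 1.50 /M²/h)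
    solid substrate ⇌ starting material, rate k2*(cs2 - [starting material]) while solid is left; crystals form when [starting material] > cs2 (solubility = 0.260 M, k = 0.0320 /h)

In dawn at 0.600 d, starting material is made, net, 1.13 times as fast as it is used up, down from 1.51 at 0.287 d, and its half-life by the reaction, 0.21 d, is shorter than the run's 0.60 d. Dawn then holds 2.18% of its solid charge as starting material beside 3.12% product, with 94.7% still solid. A neighbour of dawn charged with 0.50 M of solid substrate should reach 11.4% by m, and the computed flask gives 12.5%.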